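## Retrosynthetic overview

1. Target 15 ⇐ isopropenyl cage 12, by oxidative excision of the three-carbon unit on C13 (alkoxy-radical β-scission, loss of acetone).
2. 12 ⇐ bicyclic enol 11, by a one-flask oxidative radical cascade: C3–C11 (seven-membered bridge, homoadamantane), then C12–C13 (cyclopentane).
3. 11 ⇐ 10 ⇐ 9: cationic closure C8→C1 of a monocyclic dearomatized acylphloroglucinol builds the bicyclo[3.3.1]nonane first. A chlorine at C3 blocks that carbon and is removed in the cascade flask.
4. 9 ⇐ 2,4,6-trihydroxybenzophenone + geranyl bromide + NCS + (S)-lavandulyl triflate + prenyl bromide.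
5. Ring order: cyclohexanone ring of the bicyclo[3.3.1] core, then the seven-membered bridge, then the cyclopentane.

Assumption: (S)-lavandulol is purchased as the single enantiomer.

Numbering used below: C1 (benzoyl carbon), C2/C4/C9 (ring carbonyls), C3, C5 (geranyl carbon), C6, C7, C8 (CMe2), C10 (CH2 on C7), C11 (CH on C3), C12 (CMe2), C13 and C14 (CH2CH2 back to C3).

## Route

Step 1
Reactants: 1 2,4,6-trihydroxybenzophenone; 2 geranyl bromide
Product: 3 3-geranyl-2,4,6-trihydroxybenzophenone
Conditions: 1 (2 equiv), DBU (1.5 equiv), THF, 0 °C to rt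
Reagents that add atoms: none
Why: Phenolate C-alkylation (C-geranylation) of the electron-rich phloroglucinol ring, with excess 1 holding back double alkylation; no stereocentre is formed.

Step 2
Reactants: 3 3-geranyl-2,4,6-trihydroxybenzophenone
Product: 4 3-chloro-5-geranyl-2,4,6-trihydroxybenzophenone
Conditions: NCS (1.0 equiv), MeCN/CH2Cl2, −20 to 0 °C
Reagents that add atoms: N-chlorosuccinimide, O=C1CCC(=O)N1Cl
Why: Electrophilic aromatic chlorination at the only free ring CH, which is far more nucleophilic than the side-chain alkenes; the chlorine keeps C3 from reacting in steps 4 and 5 and leaves again in step 6.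

Step 3
Reactants: 5 (S)-lavandulol
Product: 6 (S)-lavandulyl trifluoromethanesulfonate
Conditions: Tf2O (1.1 equiv), 2,6-lutidine (1.3 equiv), CH2Cl2, −78 °C; cold filtration, used at once
Reagents that add atoms: trifluoromethanesulfonic anhydride, O=S(=O)(OS(=O)(=O)C(F)(F)F)C(F)(F)F
Why: O-sulfonylation of the primary alcohol gives an electrophile reactive enough for a β-branched carbon; the stereocentre (later C7) is not touched.

Step 4
Reactants: 4 3-chloro-5-geranyl-2,4,6-trihydroxybenzophenone; 6 (S)-lavandulyl trifluoromethanesulfonate; 7 prenyl bromide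
Product: 9 1-benzoyl-3-chloro-5-geranyl-5-lavandulyl-3-prenylcyclohexane-2,4,9-trione (C1 enolized; formed together with its C5 epimer), via monoalkylated chloro-enolate 8 (not isolated)
Conditions: LiN(SiMe3)2 (3.3 equiv), THF, −78 to 0 °C, add 6; then 7 (1.5 equiv), 0 °C to rt; 1 M HCl work-up
Reagents that add atoms: none
Why: Alkylative dearomatization: the lithium phenolate is C-alkylated at the geranyl-bearing carbon, and the remaining chloro-enolate is then C-prenylated at C3; C7 comes unchanged from 5, C5 forms without control (about 1:1, the unwanted epimer is removed after step 5), and the C3 mixture is erased in step 6.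

Step 5
Reactants: 9 1-benzoyl-3-chloro-5-geranyl-5-lavandulyl-3-prenylcyclohexane-2,4,9-trione
Product: 10 1-benzoyl-3-chloro-5-geranyl-8,8-dimethyl-3,7-diprenylbicyclo[3.3.1]nonane-2,4,9-trione (7-endo; C3 epimers)
Conditions: HCO2H (0.05 M), rt, 12 h; chromatography removes the 7-exo isomer that arises from the C5 epimer of 9
Reagents that add atoms: none
Why: Biomimetic cationic cyclization: Markovnikov protonation of the isopropenyl group gives the tertiary C8 cation, which can be captured at carbon only by the enolized C1 (C3 is quaternary, and O-capture is reversible in formic acid); C1 is set by the tether, and the C5/C7 relationship of 9 places the C7 prenyl endo.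

Step 6
Reactants: 10 1-benzoyl-3-chloro-5-geranyl-8,8-dimethyl-3,7-diprenylbicyclo[3.3.1]nonane-2,4,9-trione
Product: 12 13-isopropenyl cage trione (target skeleton carrying a prop-1-en-2-yl group on C13), via dechlorinated bicyclic enol 11 (not isolated)
Conditions: Zn dust (5 equiv), AcOH, rt, 30 min; filter; then Mn(OAc)3·2H2O (2.5 equiv), Cu(OAc)2·H2O (0.2 equiv), degassed AcOH, rt to 40 °C
Reagents that add atoms: none
Why: Zinc removes the chlorine to unveil the C3–H diketone; Mn(OAc)3 then starts an oxidative free-radical cascade (C3 radical 7-exo onto the endo prenyl, tertiary C12 radical 5-exo onto the C3 prenyl, Cu(OAc)2 oxidation of the last radical to the isopropenyl alkene); C3 is fixed by the cage, and C11 by the alkene face that adds (the rotamer with the CMe2 end under C2 gives the drawn configuration).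

Step 7
Reactants: 12 13-isopropenyl cage trione
Product: 15 the target (CNP0168637.1), via triethylsilyl peroxide 13 (not isolated), via tertiary hydroperoxide 14 (not isolated)
Conditions: Co(acac)2 (10 mol %), Et3SiH (1.5 equiv), O2 (1 atm), ClCH2CH2Cl, rt; evaporate; then FeSO4·7H2O (1.5 equiv), PhSH (3 equiv), MeOH, rt
Reagents that add atoms: none
Why: Isayama–Mukaiyama hydroperoxysilylation (cobalt-hydride hydrogen-atom transfer, faster at the 1,1-disubstituted alkene than at the trisubstituted ones), methanolysis, then divalent-iron reduction to the alkoxy radical, β-scission with loss of acetone and hydrogen-atom transfer from PhSH to the C13 radical; C13 becomes CH2 and no other stereocentre is touched.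

## Compound list

1 | 2,4,6-trihydroxybenzophenone | O=C(c1ccccc1)c1c(O)cc(O)cc1O | starting material
2 | geranyl bromide, (E)-1-bromo-3,7-dimethylocta-2,6-diene | CC(C)=CCC/C(C)=C/CBr | starting material
3 | 3-geranyl-2,4,6-trihydroxybenzophenone | CC(C)=CCC/C(C)=C/Cc1c(O)cc(O)c(C(=O)c2ccccc2)c1O | intermediate
4 | 3-chloro-5-geranyl-2,4,6-trihydroxybenzophenone | CC(C)=CCC/C(C)=C/Cc1c(O)c(Cl)c(O)c(C(=O)c2ccccc2)c1O | intermediate
5 | (S)-lavandulol, (S)-5-methyl-2-(prop-1-en-2-yl)hex-4-en-1-ol | OC[C@@H](CC=C(C)C)C(C)=C | starting material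
6 | (S)-lavandulyl trifluoromethanesulfonate | FC(F)(F)S(=O)(=O)OC[C@@H](CC=C(C)C)C(C)=C | intermediate
7 | prenyl bromide, 1-bromo-3-methylbut-2-ene | CC(C)=CCBr | starting material
8 | monoalkylated chloro-enolate (drawn as the neutral dienol; lithium salt in the flask): 2-benzoyl-4-chloro-6-geranyl-3,5-dihydroxy-6-lavandulylcyclohexa-2,4-dienone | CC(C)=CCC/C(C)=C/C[C@@]1(C[C@@H](CC=C(C)C)C(C)=C)C(=O)C(Cl)=C(O)C(C(=O)c2ccccc2)=C1O | intermediate
9 | 1-benzoyl-3-chloro-5-geranyl-5-lavandulyl-3-prenylcyclohexane-2,4,9-trione, C1 enolized; C5 epimer that leads to the 7-endo bicycle; C3 epimers | CC(C)=CCC/C(C)=C/C[C@@]1(C[C@@H](CC=C(C)C)C(C)=C)C(=O)C(Cl)(CC=C(C)C)C(=O)C(C(=O)c2ccccc2)=C1O | intermediate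
10 | 1-benzoyl-3-chloro-5-geranyl-8,8-dimethyl-3,7-diprenylbicyclo[3.3.1]nonane-2,4,9-trione, 7-endo (C7 prenyl on the side of the C2–C3–C4 bridge); C3 epimers | CC(C)=CCC/C(C)=C/C[C@@]12C[C@@H](CC=C(C)C)C(C)(C)[C@](C(=O)c3ccccc3)(C2=O)C(=O)C(Cl)(CC=C(C)C)C1=O | intermediate
11 | 1-benzoyl-5-geranyl-4-hydroxy-8,8-dimethyl-3,7-diprenylbicyclo[3.3.1]non-3-ene-2,9-dione, 7-endo (enol tautomers) | CC(C)=CCC/C(C)=C/C[C@@]12C[C@@H](CC=C(C)C)C(C)(C)[C@](C(=O)c3ccccc3)(C2=O)C(=O)C(CC=C(C)C)=C1O | intermediate
12 | 13-isopropenyl cage trione (C13 configuration not defined; it is lost in step 7) | CC(C)=CCC/C(C)=C/C[C@@]12C[C@H]3C[C@@H]4C(C)(C)C(C(C)=C)C[C@]4(C1=O)C(=O)[C@@](C(=O)c1ccccc1)(C2=O)C3(C)C | intermediate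
13 | triethylsilyl peroxide of 12 (Et3SiOO–CMe2 on C13) | CC(C)=CCC/C(C)=C/C[C@@]12C[C@H]3C[C@@H]4C(C)(C)C(C(C)(C)OO[Si](CC)(CC)CC)C[C@]4(C1=O)C(=O)[C@@](C(=O)c1ccccc1)(C2=O)C3(C)C | intermediate
14 | tertiary hydroperoxide (HOO–CMe2 on C13) | CC(C)=CCC/C(C)=C/C[C@@]12C[C@H]3C[C@@H]4C(C)(C)C(C(C)(C)OO)C[C@]4(C1=O)C(=O)[C@@](C(=O)c1ccccc1)(C2=O)C3(C)C | intermediate
15 | CNP0168637.1 | CC(C)=CCC/C(C)=C/C[C@@]12C[C@H]3C[C@@H]4C(C)(C)CC[C@]4(C1=O)C(=O)[C@@](C(=O)c1ccccc1)(C2=O)C3(C)C | target

## Step count and risks

Total steps: 7. Longest linear sequence: 6 (steps 1, 2, 4, 5, 6, 7 from compound 1).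

**Risk 1, step 6 (C11 configuration).** The cascade itself has close analogy, but the face of the C7 prenyl alkene that adds to the C3 radical is not secured. The rotamer with the CMe2 end on the C4/C6 side avoids the C8 methyl groups and may well dominate, which would give the C11 epimer of 12. The fallback makes the C3–C11 bond by a stereospecific SN2 reaction instead. It sets out from 5. Epoxidation of the trisubstituted alkene with the ent-Shi ketone and Oxone gives (S)-lavandulol (S)-epoxide F4. Triflation gives epoxy triflate F5. One-pot alkylation of 4 with F5 and then 7, as in step 4, gives the epoxy analogue of 9 F6. Zinc in THF/AcOH then removes the chlorine, and the zinc enolate opens the epoxide at C11 with inversion to give the C3–C11-bonded tertiary alcohol F7. Formic acid closes C8→C1 (C3 is now quaternary) and ionizes the tertiary alcohol, so that the C12 cation is captured by the C3 prenyl alkene; loss of a proton comes back to the route at 12.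

**Risk 2, step 5 (cationic closure at C1).** Formic acid may also protonate the geranyl alkenes, and capture of the C8 cation by the enol oxygen competes. The fallback sets out from 9. A cobalt-hydride Markovnikov hydroalkoxylation of the isopropenyl group alone (Co(salen) catalyst, N-fluoro-2,4,6-trimethylpyridinium triflate, PhSiH3, rt) gives the O-bridged dihydropyran isomer F3. Catalytic Me3SiOTf in CH2Cl2 at −40 °C then ionizes only this tertiary enol ether, and the C8 cation is recaptured at C1; this comes back to the route at 10.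

**Risk 3, step 4 (quaternary centre with a β-branched triflate).** O-alkylation, or alkylation at the chlorine-bearing carbon, may win. The fallback changes the order so that the hindered electrophile meets a free ring CH and the reactive allylic bromide builds the quaternary centre. It sets out from 1 and 6. C-alkylation with LiN(SiMe3)2 in THF gives 3-lavandulyl-2,4,6-trihydroxybenzophenone F1. NCS gives 3-chloro-5-lavandulyl-2,4,6-trihydroxybenzophenone F2. Dearomatizing geranylation with 2, then prenylation with 7 in the same flask (LiN(SiMe3)2, THF), comes back to the route at 9.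

## Further compounds

F1 | step 4 | 3-lavandulyl-2,4,6-trihydroxybenzophenone | O=C(c1ccccc1)c1c(O)cc(O)c(C[C@@H](CC=C(C)C)C(C)=C)c1O
F2 | step 4 | 3-chloro-5-lavandulyl-2,4,6-trihydroxybenzophenone | O=C(c1ccccc1)c1c(O)c(Cl)c(O)c(C[C@@H](CC=C(C)C)C(C)=C)c1O
F3 | step 5 | O-bridged dihydropyran isomer of 9 (C8–O–C9 enol ether) | CC(C)=CCC/C(C)=C/C[C@]12C[C@@H](CC=C(C)C)C(C)(C)OC1=C(C(=O)c3ccccc3)C(=O)C(Cl)(CC=C(C)C)C2=O
F4 | step 6 | (S)-lavandulol (S)-epoxide, (S)-2-(prop-1-en-2-yl)-3-[(S)-3,3-dimethyloxiran-2-yl]propan-1-ol | OC[C@@H](C[C@@H]1OC1(C)C)C(C)=C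
F5 | step 6 | epoxy triflate | FC(F)(F)S(=O)(=O)OC[C@@H](C[C@@H]1OC1(C)C)C(C)=C
F6 | step 6 | epoxy analogue of 9 | CC(C)=CCC/C(C)=C/C[C@@]1(C[C@@H](C[C@@H]2OC2(C)C)C(C)=C)C(=O)C(Cl)(CC=C(C)C)C(=O)C(C(=O)c3ccccc3)=C1O
F7 | step 6 | C3–C11-bonded tertiary alcohol (bicyclo[4.3.1]decane; 2-hydroxypropan-2-yl on C11; isopropenyl on C7) | CC(C)=CCC/C(C)=C/C[C@@]12C[C@H](C(C)=C)C[C@H](C(C)(C)O)[C@@](CC=C(C)C)(C1=O)C(=O)C(C(=O)c3ccccc3)=C2O
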